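## Hansfordiol D from cardanol triene: late meta C–H borylation–oxidation

**Compound numbers used throughout**
1 cardanol triene; 2 its triisopropylsilyl ether; 3 primary pinacol boronate; 4 ethyl 2,4,6-triisopropylbenzoate; 5 lithiated 4; 6 boronate complex; 7 secondary boronic ester; 8 (S)-alcohol; 9 bis-silyl ether (key-step precursor); 10 bis(pinacolato)diboron; 11 aryl boronate; 12 monosilyl resorcinol (key-step product); 13 Hansfordiol D.

Chain carbons are counted C1 to C17 from the ring. Ring positions are named as in the cardanol-derived intermediates: oxygen on ring C1, chain on ring C3, new oxygen at ring C5.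

Assumption: 1 is the triene fraction of commercial cardanol, separated from the saturated, monoene and diene congeners by argentation or reversed-phase chromatography; 4, 10 and (+)-sparteine are bought. All operations are run under argon because of the doubly allylic C10–H bonds.

## Analysis of the target

Hansfordiol D (13) is a 5-alkylresorcinol: one benzene ring with two hydroxyl groups in a 1,3-relationship and, meta to both, an unbranched C17 chain. The chain holds a skipped (8Z,11Z)-diene with a doubly allylic methylene at C10 and, three methylenes further out, the only stereocentre, the (S)-configured secondary carbinol C16 next to the terminal methyl C17. With a single stereocentre there is no relative configuration to set; the stereochemical content is the absolute configuration at C16 and the two Z geometries. The sensitive parts are the C10–H bonds (hydrogen abstraction, autoxidation, base- or metal-hydride-induced shift of the alkenes into conjugation), the Z geometries themselves, and the electron-rich resorcinol, which oxidises readily as its phenolate. The difficulty is that ring pattern, diene and carbinol are too far apart to help one another, so a synthesis from small pieces spends most of its steps on placing two Z-alkenes at fixed distances from both ends. The feature that removes this burden is that the ring, chain C1–C15, both Z-alkenes at C8 and C11 and one phenolic oxygen are already joined in the triene component of cardanol (1), which ends in a C14=C15 vinyl group exactly where the missing C16–C17 unit must be attached. What 1 lacks on the ring is the second oxygen at ring C5, meta to both the existing oxygen and the chain: electrophilic substitution cannot reach it, but it is the only ring C–H flanked by two hydrogens, which is the site a sterically governed C–H borylation selects.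

## Retrosynthetic reasoning

**13 to 12.** The last disconnection is of two O–Si bonds. In 12 the C16 oxygen is a tert-butyldimethylsilyl ether and one ring oxygen a triisopropylsilyl ether. Both fall in one desilylation, so the free resorcinol and the free carbinol appear only at the very end.

**12 to 9 and 10.** The ring C5–O bond is cut and traced, through the C5–B bond of 11, to the C5–H bond of 9. This oxygen is the one ring substituent the feedstock lacks, and no classical substitution places it. Cutting here lets all chain chemistry run on a simple phenol ether and puts the one uncertain transformation late, on material whose chain and stereocentre are complete. The forward reaction must choose C5–H over C2, C4 and C6 and must leave the two Z-alkenes and C10–H2 untouched. The aryl oxygen carries the triisopropylsilyl group because its bulk closes the positions next to oxygen and because this ether withstands the organolithium reagent and the aqueous oxidations of the route.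

**9 to 8.** The C16 O–Si bond is cut. A free hydroxyl would consume boron reagent in the key step, so it is capped one step earlier.

**8 to 3 and 4.** The chain is cut between C15 and C16. C16 and C17 come from the O-ethyl group of 4; the chain enters as the primary boronic ester 3. Forward, 4 is deprotonated enantioselectively to 5, which adds to boron of 3 to give 6; a 1,2-shift forms the C15–C16 bond in 7, and oxidation of the C–B bond gives the carbinol. This is a reagent-controlled way to set an isolated stereocentre far from any other functionality, with the chain component as the limiting reagent. A catalytic asymmetric addition of a chain-derived organozinc reagent to a two-carbon carbonyl partner was considered for the same bond and set aside: such reagents pass on only one of their two alkyl groups, and the smallest carbonyl partner offers the least differentiation of its faces.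

**3 to 2.** The C15–B bond is cut. Forward, an anti-Markovnikov hydroboration must take the monosubstituted C14=C15 alkene and ignore the two Z-disubstituted ones, without moving any double bond.

**2 to 1.** The aryl O–Si bond is cut; 1 is the starting material.

## Alternatives that were turned down

Alternative 1: The resorcinol ring itself is disconnected, three ring bonds being cut so that the arene is built last on the finished chain by a Danheiser benzannulation. Forward, the 3-alkylcyclobutenone A1 would be heated with (triisopropylsilyloxy)acetylene A2. Electrocyclic opening of A1 to a vinylketene, [2+2] addition of A2, a second four-electron opening and a six-electron closure would give the monosilyl resorcinol A3, which is the same compound as 12. In its favour, the 1,3,5-pattern follows from the connectivity of the annulation, so no site-selectivity question arises, and the two oxygens come out differentiated; on regiochemical certainty this plan is stronger than a C–H functionalisation. Against it, the problem only moves into A1: its whole chain with both Z-alkenes and the C16 carbinol must be assembled from small pieces before a strained, nucleophile-sensitive cyclobutenone is attached, and the usual ketene cycloaddition route to cyclobutenones does not tolerate bystander alkenes. The annulation also asks the skipped diene to sit through prolonged heating beside ketene intermediates. A1 alone would cost more steps than the whole chosen route, which takes ring, aryl–chain bond and diene from 1 and pays with a selectivity question confined to one step.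

Alternative 2: The chain is cut on both sides of C8=C9, at C7–C8 and C9–C10, the two alkene carbons coming from acetylene A4. The Grignard reagent A5 would be converted with the copper salt A6, which is CuBr·SMe2, into an organocopper reagent that adds syn across A4. The resulting (Z)-alkenylcopper species would be alkylated in the same flask by the (Z)-allylic bromide A7 to give the fully protected target A8. In its favour, the plan is convergent, both Z geometries follow from mechanism, the arene carries both oxygens from the outset, and nothing depends on the composition of a natural feedstock. In convergence and in certainty of the oxygenation pattern it is as strong as or stronger than the chosen plan. Against it, A5 and A7 each need a multistep preparation, A7 is a cis-allylic halide prone to E/Z and allylic scrambling, the allylation can leak into the branched SN2' product, and gaseous A4 together with a full equivalent of the monovalent copper salt A6 is awkward to run. The total would be roughly twice the step count of the chosen route, which buys the diene instead of building it.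

Alternative 3: The bond between the ring and chain C1 is cut, the chain coming from a C18 carboxylic acid that loses its carboxyl carbon. The N-hydroxyphthalimide ester A9 of the silyl-protected hydroxy acid A10 would be coupled with the arylzinc chloride A11 under the nickel precatalyst A12, which is NiCl2·glyme, and a bipyridine ligand. Single-electron reduction of A9, decarboxylation to the primary C1 radical and capture at the nickel centre derived from A12 would give the tris-silyl ether A13. In its favour, this is a direct sp2–sp3 union under mild conditions with the resorcinol unit bought complete, so the ring regiochemistry is again beyond question. Against it, A10 with its ω-1 hydroxyl of defined configuration is not an article of commerce; making it costs a chain synthesis as long as in Alternative 2 or an enzymatic hydroxylation of uncertain positional selectivity. The coupling also generates a primary alkyl radical in a medium full of doubly allylic C–H bonds, the weakest in the molecule, so hydrogen transfer and diene scrambling compete. The chosen route needs no radical and finds the aryl–chain bond already made in 1; what it gives up is the freedom to vary the arene.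

Key step: step 5

## Route

Step 1
Reactants: 1 cardanol triene (3-[(8Z,11Z)-pentadeca-8,11,14-trien-1-yl]phenol)
Product: 2 triisopropyl{3-[(8Z,11Z)-pentadeca-8,11,14-trien-1-yl]phenoxy}silane
Conditions: iPr3SiCl (1.2 equiv), imidazole (2.5 equiv), DMF, rt
Reagents that add atoms: triisopropylsilyl chloride, CC(C)[Si](Cl)(C(C)C)C(C)C
Why: Imidazole-promoted O-silylation of a phenol; the triene is inert. The triisopropylsilyl ether is chosen because it withstands the organolithium and perborate steps ahead and adds bulk beside ring C2 and C6.

Step 2
Reactants: 2 triisopropyl{3-[(8Z,11Z)-pentadeca-8,11,14-trien-1-yl]phenoxy}silane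
Product: 3 4,4,5,5-tetramethyl-2-{(4Z,7Z)-15-[3-(triisopropylsilyloxy)phenyl]pentadeca-4,7-dien-1-yl}-1,3,2-dioxaborolane
Conditions: HBpin (1.2 equiv), [Ir(cod)Cl]2 (1.5 mol %), Ph2PCH2PPh2 (3 mol %), CH2Cl2, rt
Reagents that add atoms: pinacolborane, CC1(C)OBOC1(C)C
Why: Catalysed anti-Markovnikov hydroboration of a monosubstituted alkene; the catalyst formed from [Ir(cod)Cl]2 and Ph2PCH2PPh2 inserts only the unhindered vinyl group and places boron on the terminal carbon C15. The 1,2-disubstituted Z-alkenes insert far more slowly and should remain.

Step 3
Reactants: 3 4,4,5,5-tetramethyl-2-{(4Z,7Z)-15-[3-(triisopropylsilyloxy)phenyl]pentadeca-4,7-dien-1-yl}-1,3,2-dioxaborolane; 4 ethyl 2,4,6-triisopropylbenzoate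
Product: 8 (2S,6Z,9Z)-17-[3-(triisopropylsilyloxy)phenyl]heptadeca-6,9-dien-2-ol, via lithiated ester 5 (not isolated), via boronate complex 6 (not isolated), via secondary boronic ester 7 (not isolated)
Conditions: 4 (1.3 equiv), (+)-sparteine (1.3 equiv), sBuLi (1.25 equiv), Et2O, −78 °C, 5 h; then 3 (1.0 equiv), −78 °C, 1 h, then 35 °C, 2 h; then NaBO3·4H2O (5 equiv), THF/H2O, rt
Reagents that add atoms: sodium perborate tetrahydrate (NaBO3·4H2O), [Na+].[Na+].O[B-]1(O)OO[B-](O)(O)OO1
Why: Lithiation–borylation (a Hoppe-type chiral carbenoid in a Matteson-type 1,2-metallate rearrangement): sBuLi/(+)-sparteine removes the pro-R hydrogen of the OCH2 group of 4 to give configurationally stable (R)-5, which adds to boron of 3 with retention to give 6. On warming, the chain migrates from boron to carbon anti to the departing triisopropylbenzoate (inversion) to give (S)-7, and perborate turns C–B into C–O with retention, so C16 is S in 8. Because sBuLi is the limiting reagent and is consumed before 3 is added, no free alkyllithium meets C10–H2 or the aryl silyl ether.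

Step 4
Reactants: 8 (2S,6Z,9Z)-17-[3-(triisopropylsilyloxy)phenyl]heptadeca-6,9-dien-2-ol
Product: 9 tert-butyldimethyl({(2S,6Z,9Z)-17-[3-(triisopropylsilyloxy)phenyl]heptadeca-6,9-dien-2-yl}oxy)silane
Conditions: tBuMe2SiCl (1.5 equiv), imidazole (3 equiv), DMF, rt
Reagents that add atoms: tert-butyldimethylsilyl chloride, CC(C)(C)[Si](C)(C)Cl
Why: Standard silylation of a secondary alcohol with no change at C16. It removes the only protic group, which would otherwise consume boron reagent in step 5.

Step 5
Reactants: 9 tert-butyldimethyl({(2S,6Z,9Z)-17-[3-(triisopropylsilyloxy)phenyl]heptadeca-6,9-dien-2-yl}oxy)silane; 10 bis(pinacolato)diboron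
Product: 12 3-[(8Z,11Z,16S)-16-(tert-butyldimethylsilyloxy)heptadeca-8,11-dien-1-yl]-5-(triisopropylsilyloxy)phenol, via aryl boronate 11 (not isolated)
Conditions: [Ir(OMe)(cod)]2 (1.5 mol %), 4,4'-di-tert-butyl-2,2'-bipyridine (3 mol %), 10 (1.0 equiv), THF, rt to 50 °C; then NaBO3·4H2O (3 equiv), THF/H2O, rt
Reagents that add atoms: sodium perborate tetrahydrate (NaBO3·4H2O), [Na+].[Na+].O[B-]1(O)OO[B-](O)(O)OO1
Why: [Ir(OMe)(cod)]2, the bipyridine (dtbpy) and 10 form the 16-electron tris(boryl) complex Ir(dtbpy)(Bpin)3 of trivalent iridium, which cleaves an arene C–H bond by oxidative addition to a pentavalent iridium aryl hydride and releases 11 by C–B reductive elimination; 10 then restores the tris(boryl) complex and leaves pinacolborane. In the second stage the peroxo anion from perborate adds to boron of 11, the aryl group shifts from boron to oxygen with loss of borate, and hydrolysis of the aryl borate frees phenol 12. The closest known reaction type is the sterically governed iridium-catalysed borylation of 1,3-disubstituted benzenes with oxidation of the boronate in the same flask to 3,5-disubstituted phenols. No ring is closed and no stereocentre is formed; C16 and both Z-alkenes are spectators. Three selectivities are needed. Among the ring positions, the crowded tris(boryl) complex cannot approach a C–H bond next to a substituent, so C2, C4 and C6 are closed and C5, the only C–H with hydrogen on both sides, should react; the triisopropylsilyl group makes the oxygen side as forbidding as the alkyl side. Between arene and chain, 1,2-disubstituted Z-alkenes insert into Ir–H and Ir–B bonds much more slowly than monosubstituted ones, and one equivalent of 10 at low temperature keeps the hydride by-product from being forced onto them. In the oxidation, perborate is a nucleophilic oxidant that attacks the empty orbital on boron and does not epoxidise isolated alkenes, and the hindered aryl O–Si bond should withstand its mild alkalinity.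

Step 6
Reactants: 12 3-[(8Z,11Z,16S)-16-(tert-butyldimethylsilyloxy)heptadeca-8,11-dien-1-yl]-5-(triisopropylsilyloxy)phenol
Product: 13 Hansfordiol D, 5-[(8Z,11Z,16S)-16-hydroxyheptadeca-8,11-dien-1-yl]benzene-1,3-diol
Conditions: Bu4NF (3 equiv), THF, 0 °C to rt, argon; aqueous work-up at pH 7
Reagents that add atoms: none
Why: Fluoride-induced cleavage of both Si–O bonds, driven by Si–F bond formation; the aryl ether falls quickly and the secondary alkyl ether within hours. No bond to C16 and no alkene is touched, and exclusion of air protects the resorcinolate until work-up.

## Compound list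

1 | cardanol triene, 3-[(8Z,11Z)-pentadeca-8,11,14-trien-1-yl]phenol | C=CC/C=C\C/C=C\CCCCCCCc1cccc(O)c1 | starting material
2 | triisopropyl{3-[(8Z,11Z)-pentadeca-8,11,14-trien-1-yl]phenoxy}silane | C=CC/C=C\C/C=C\CCCCCCCc1cccc(O[Si](C(C)C)(C(C)C)C(C)C)c1 | intermediate
3 | 4,4,5,5-tetramethyl-2-{(4Z,7Z)-15-[3-(triisopropylsilyloxy)phenyl]pentadeca-4,7-dien-1-yl}-1,3,2-dioxaborolane | CC1(C)OB(CCC/C=C\C/C=C\CCCCCCCc2cccc(O[Si](C(C)C)(C(C)C)C(C)C)c2)OC1(C)C | intermediate
4 | ethyl 2,4,6-triisopropylbenzoate | CCOC(=O)c1c(C(C)C)cc(C(C)C)cc1C(C)C | starting material
5 | (R)-1-lithioethyl 2,4,6-triisopropylbenzoate, as its (+)-sparteine complex | C[C@@H]([Li])OC(=O)c1c(C(C)C)cc(C(C)C)cc1C(C)C | intermediate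
6 | lithium borate complex of 3 and 5, (R) at the oxygen-bearing carbon | [Li+].C[C@H](OC(=O)c1c(C(C)C)cc(C(C)C)cc1C(C)C)[B-]1(CCC/C=C\C/C=C\CCCCCCCc2cccc(O[Si](C(C)C)(C(C)C)C(C)C)c2)OC(C)(C)C(C)(C)O1 | intermediate
7 | 4,4,5,5-tetramethyl-2-{(2S,6Z,9Z)-17-[3-(triisopropylsilyloxy)phenyl]heptadeca-6,9-dien-2-yl}-1,3,2-dioxaborolane | C[C@H](B1OC(C)(C)C(C)(C)O1)CCC/C=C\C/C=C\CCCCCCCc1cccc(O[Si](C(C)C)(C(C)C)C(C)C)c1 | intermediate
8 | (2S,6Z,9Z)-17-[3-(triisopropylsilyloxy)phenyl]heptadeca-6,9-dien-2-ol | C[C@H](O)CCC/C=C\C/C=C\CCCCCCCc1cccc(O[Si](C(C)C)(C(C)C)C(C)C)c1 | intermediate
9 | tert-butyldimethyl({(2S,6Z,9Z)-17-[3-(triisopropylsilyloxy)phenyl]heptadeca-6,9-dien-2-yl}oxy)silane | C[C@H](O[Si](C)(C)C(C)(C)C)CCC/C=C\C/C=C\CCCCCCCc1cccc(O[Si](C(C)C)(C(C)C)C(C)C)c1 | intermediate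
10 | bis(pinacolato)diboron | CC1(C)OB(OC1(C)C)B1OC(C)(C)C(C)(C)O1 | starting material
11 | 2-{3-[(8Z,11Z,16S)-16-(tert-butyldimethylsilyloxy)heptadeca-8,11-dien-1-yl]-5-(triisopropylsilyloxy)phenyl}-4,4,5,5-tetramethyl-1,3,2-dioxaborolane | C[C@H](O[Si](C)(C)C(C)(C)C)CCC/C=C\C/C=C\CCCCCCCc1cc(B2OC(C)(C)C(C)(C)O2)cc(O[Si](C(C)C)(C(C)C)C(C)C)c1 | intermediate
12 | 3-[(8Z,11Z,16S)-16-(tert-butyldimethylsilyloxy)heptadeca-8,11-dien-1-yl]-5-(triisopropylsilyloxy)phenol | C[C@H](O[Si](C)(C)C(C)(C)C)CCC/C=C\C/C=C\CCCCCCCc1cc(O)cc(O[Si](C(C)C)(C(C)C)C(C)C)c1 | intermediate
13 | Hansfordiol D, 5-[(8Z,11Z,16S)-16-hydroxyheptadeca-8,11-dien-1-yl]benzene-1,3-diol | C[C@H](O)CCC/C=C\C/C=C\CCCCCCCc1cc(O)cc(O)c1 | target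

## Step count and risk

Total step count: 6
Longest linear sequence: 6 steps (1 to 13)

**Step 5 (key step).** The most likely failure is consumption of the chain alkenes before the arene is fully borylated. This could happen by iridium-catalysed addition of the pinacolborane by-product to C8=C9 or C11=C12, or by migration of the skipped diene into conjugation through hydride addition–elimination around C10. The arene carries two donor groups and so belongs to the slower arene classes, which narrows the rate gap. Partial hydrolysis of the aryl silyl ether in the perborate stage is a lesser event, since that material still converges on 13 in step 6.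

Fallback (the diene is masked while the ring is functionalised): from 9, Br2 (2 equiv, CH2Cl2, −78 °C) adds anti to both Z-alkenes to give triisopropyl{3-[(16S)-8,9,11,12-tetrabromo-16-(tert-butyldimethylsilyloxy)heptadecyl]phenoxy}silane F1 as a mixture of diastereomers. F1 is borylated with 10 under [Ir(OMe)(cod)]2 and 4,4'-di-tert-butyl-2,2'-bipyridine, as in step 5, to the tetrabromo aryl boronate F2. Zn dust (THF/AcOH, 0 °C) then removes the four bromine atoms by anti elimination, which should return both alkenes with Z geometry and give 11, where the route is rejoined; the perborate stage of step 5 then gives 12. This bromination–debromination sequence is the classical way to carry cis,cis skipped dienes of fatty acids through incompatible chemistry.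

**Step 2.** The most likely failure is migration of the terminal double bond along the chain by reversible Ir–H insertion and β-hydride elimination, into conjugation with C11=C12, which would give internal or allylic boronates. Incomplete discrimination between the vinyl group and the Z-alkenes is the second concern.

Fallback (stoichiometric, metal-free hydroboration and a borane in place of the boronic ester): from 2, 9-borabicyclo[3.3.1]nonane (THF, 0 °C to rt) hydroborates only the monosubstituted alkene to give 9-{(4Z,7Z)-15-[3-(triisopropylsilyloxy)phenyl]pentadeca-4,7-dien-1-yl}-9-borabicyclo[3.3.1]nonane F3. F3 is added at −78 °C to 5, prepared as in step 3, to give the lithium borate complex F4. On warming, the primary alkyl group migrates in preference to the bicyclic B–C bonds to give the secondary borane F5, and oxidation with NaBO3·4H2O releases 8, where the route is rejoined. Steps 2 and 3 are thereby replaced.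

**Step 3.** The most likely failure is incomplete enantioselection in the deprotonation of 4, or partial loss of configuration of 5 if the temperature rises before 3 is added. The C16 enantiomer of 8 cannot be removed by chromatography, and C16 is too remote from other functionality to be corrected later.

Fallback (enzymatic sorting of enantiomers instead of reagent control): 8 of insufficient enantiomeric purity is treated with immobilised Candida antarctica lipase B and vinyl acetate (hexane, rt). This enzyme prefers the (R)-enantiomer of methyl carbinols, so the unwanted enantiomer should be acylated to (2R,6Z,9Z)-17-[3-(triisopropylsilyloxy)phenyl]heptadeca-6,9-dien-2-yl acetate F6, which is separated by chromatography from unreacted (S)-8. The route continues from 8. The same treatment would resolve material of any enantiomeric composition, so the homologation could in the worst case be run with an achiral diamine.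

## Further compounds

F1 | step 5 | triisopropyl{3-[(16S)-8,9,11,12-tetrabromo-16-(tert-butyldimethylsilyloxy)heptadecyl]phenoxy}silane (diastereomer mixture at C8, C9, C11, C12) | C[C@H](O[Si](C)(C)C(C)(C)C)CCCC(Br)C(Br)CC(Br)C(Br)CCCCCCCc1cccc(O[Si](C(C)C)(C(C)C)C(C)C)c1
F2 | step 5 | 2-{3-[(16S)-8,9,11,12-tetrabromo-16-(tert-butyldimethylsilyloxy)heptadecyl]-5-(triisopropylsilyloxy)phenyl}-4,4,5,5-tetramethyl-1,3,2-dioxaborolane (diastereomer mixture) | C[C@H](O[Si](C)(C)C(C)(C)C)CCCC(Br)C(Br)CC(Br)C(Br)CCCCCCCc1cc(B2OC(C)(C)C(C)(C)O2)cc(O[Si](C(C)C)(C(C)C)C(C)C)c1
F3 | step 2 | 9-{(4Z,7Z)-15-[3-(triisopropylsilyloxy)phenyl]pentadeca-4,7-dien-1-yl}-9-borabicyclo[3.3.1]nonane | C1CC2CCCC(C1)B2CCC/C=C\C/C=C\CCCCCCCc1cccc(O[Si](C(C)C)(C(C)C)C(C)C)c1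
F4 | step 2 | lithium borate complex of F3 and 5, (R) at the oxygen-bearing carbon | [Li+].C[C@H](OC(=O)c1c(C(C)C)cc(C(C)C)cc1C(C)C)[B-]1(CCC/C=C\C/C=C\CCCCCCCc2cccc(O[Si](C(C)C)(C(C)C)C(C)C)c2)C2CCCC1CCC2
F5 | step 2 | 9-{(2S,6Z,9Z)-17-[3-(triisopropylsilyloxy)phenyl]heptadeca-6,9-dien-2-yl}-9-borabicyclo[3.3.1]nonane | C[C@H](B1C2CCCC1CCC2)CCC/C=C\C/C=C\CCCCCCCc1cccc(O[Si](C(C)C)(C(C)C)C(C)C)c1
F6 | step 3 | (2R,6Z,9Z)-17-[3-(triisopropylsilyloxy)phenyl]heptadeca-6,9-dien-2-yl acetate | C[C@@H](OC(C)=O)CCC/C=C\C/C=C\CCCCCCCc1cccc(O[Si](C(C)C)(C(C)C)C(C)C)c1
A1 | alternative 1 | 3-[(8Z,11Z,16S)-16-(tert-butyldimethylsilyloxy)heptadeca-8,11-dien-1-yl]cyclobut-2-en-1-one | C[C@H](O[Si](C)(C)C(C)(C)C)CCC/C=C\C/C=C\CCCCCCCC1=CC(=O)C1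
A2 | alternative 1 | (triisopropylsilyloxy)acetylene | C#CO[Si](C(C)C)(C(C)C)C(C)C
A3 | alternative 1 | 3-[(8Z,11Z,16S)-16-(tert-butyldimethylsilyloxy)heptadeca-8,11-dien-1-yl]-5-(triisopropylsilyloxy)phenol (identical with 12) | C[C@H](O[Si](C)(C)C(C)(C)C)CCC/C=C\C/C=C\CCCCCCCc1cc(O)cc(O[Si](C(C)C)(C(C)C)C(C)C)c1
A4 | alternative 2 | acetylene | C#C
A5 | alternative 2 | {7-[3,5-bis(methoxymethoxy)phenyl]heptyl}magnesium bromide | COCOc1cc(CCCCCCC[Mg]Br)cc(OCOC)c1
A6 | alternative 2 | CuBr·SMe2, copper bromide dimethyl sulfide complex | CSC.Br[Cu]
A7 | alternative 2 | (S,Z)-[(8-bromooct-6-en-2-yl)oxy](tert-butyl)dimethylsilane | C[C@H](O[Si](C)(C)C(C)(C)C)CCC/C=C\CBr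
A8 | alternative 2 | tert-butyl({(2S,6Z,9Z)-17-[3,5-bis(methoxymethoxy)phenyl]heptadeca-6,9-dien-2-yl}oxy)dimethylsilane | C[C@H](O[Si](C)(C)C(C)(C)C)CCC/C=C\C/C=C\CCCCCCCc1cc(OCOC)cc(OCOC)c1
A9 | alternative 3 | 1,3-dioxoisoindolin-2-yl (9Z,12Z,17S)-17-(tert-butyldimethylsilyloxy)octadeca-9,12-dienoate | C[C@H](O[Si](C)(C)C(C)(C)C)CCC/C=C\C/C=C\CCCCCCCC(=O)ON1C(=O)c2ccccc2C1=O
A10 | alternative 3 | (9Z,12Z,17S)-17-hydroxyoctadeca-9,12-dienoic acid | C[C@H](O)CCC/C=C\C/C=C\CCCCCCCC(=O)O
A11 | alternative 3 | [3,5-bis(tert-butyldimethylsilyloxy)phenyl]zinc chloride | CC(C)(C)[Si](C)(C)Oc1cc([Zn]Cl)cc(O[Si](C)(C)C(C)(C)C)c1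
A12 | alternative 3 | NiCl2·glyme, nickel dichloride 1,2-dimethoxyethane complex | COCCOC.Cl[Ni]Cl
A13 | alternative 3 | tris(tert-butyldimethylsilyl) ether of Hansfordiol D | C[C@H](O[Si](C)(C)C(C)(C)C)CCC/C=C\C/C=C\CCCCCCCc1cc(O[Si](C)(C)C(C)(C)C)cc(O[Si](C)(C)C(C)(C)C)c1
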